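**Retrosynthetic overview**

- Plakortide N 32 ⇐ methyl ester 30 ⇐ C2–C3 bond (silyl ketene acetal 29 onto a cyclic peroxycarbenium ion at C3) ⇐ C6–C7 bond (alkenyltrifluoroborate 12 onto a cyclic peroxycarbenium ion at C6) ⇐ (4S)-4,6-diethyl-3,6-dimethoxy-1,2-dioxane 26.
- 26 ⇐ 25 ⇐ one-flask union of three components: allenylsilane ketal 20 (C4, C5, C6 and the carbons of both ring ethyl groups), H2O2 (O1–O2) and HC(OMe)3 (C3). The 1,2-dioxane, the only ring of the route, is closed there by the C3–C4 bond.
- Enabling feature: in the ring O1–O2–C3–C4–C5–C6 both carbons on the peroxide bridge (C3 and C6) are at carbonyl level (masked aldehyde and masked ketone). Their carbon substituents (CH2CO2H at C3, alkenyl at C6) are both axial on the chair whose C4 and C6 ethyl groups are equatorial. C3 can therefore enter as an orthoformate carbon that is attacked by C4, and both appendages can follow by axial attack on peroxycarbenium ions.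
- Stereochemical relay: carbinol of 17 (3S) → allene axis of 20 → C4 (anti SE2′ in the ring closure) → C6, then C3 (axial additions). C10 is set separately in the side chain by an asymmetric ethylation followed by Johnson–Claisen transfer.
- Side chain 12: enal 1 → allylic alcohol 2 → ester 5 → alkyne 7 → carbocupration/iodination (9) → trifluoroborate 12.

Key step: step 10

Remark: ring compounds are named with the atom numbering of the target (O1, O2, C3 to C6; C6 is the quaternary carbon). The acetal carbons C3 and C6 of 23 to 28 form as epimer mixtures; these converge because both centres are ionised later.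

**Route**

Step 1
Reactants: 1 (E)-pent-2-enal
Product: 2 (3R,4E)-hept-4-en-3-ol
Conditions: Et2Zn (1.5 equiv), (+)-3-exo-morpholinoisoborneol [(+)-MIB, 4 mol %], hexane/toluene, 0 °C; then 1 M HCl, 0 °C
Reagents that add atoms: diethylzinc, CC[Zn]CC
Why: amino-alcohol-catalysed enantioselective 1,2-addition of a dialkylzinc to an enal; the ligand enantiomer is the one that delivers ethyl to the aldehyde face giving the 3R carbinol, the centre that is later relayed to C10.

Step 2
Reactants: 2 (3R,4E)-hept-4-en-3-ol; 3 triethyl orthoacetate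
Product: 5 ethyl (3R,4E)-3-ethylhept-4-enoate, via ketene acetal 4 (not isolated)
Conditions: 3 (6 equiv, neat), EtCO2H (5 mol %), 140 °C, EtOH distilled off
Reagents that add atoms: none
Why: Johnson–Claisen rearrangement through a chair with the carbinol ethyl group equatorial, so the [3,3] shift transfers the 3R centre suprafacially to the new stereocentre (3R, the later C10) and forms the E alkene (the later C11=C12).

Step 3
Reactants: 5 ethyl (3R,4E)-3-ethylhept-4-enoate
Product: 6 (3R,4E)-3-ethylhept-4-enal
Conditions: i-Bu2AlH (DIBAL-H, 1.05 equiv), CH2Cl2, −78 °C; aq. potassium sodium tartrate (KNaC4H4O6)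
Reagents that add atoms: none
Why: partial reduction of an ester, which stops at the aluminium hemiacetal at −78 °C; the stereocentre is β to the carbonyl group and cannot epimerise.

Step 4
Reactants: 6 (3R,4E)-3-ethylhept-4-enal
Product: 7 (4R,5E)-4-ethyloct-5-en-1-yne
Conditions: dimethyl (1-diazo-2-oxopropyl)phosphonate (1.3 equiv), K2CO3 (2 equiv), MeOH, 0 °C to rt
Reagents that add atoms: dimethyl (1-diazo-2-oxopropyl)phosphonate, COP(=O)(OC)C(=[N+]=[N-])C(C)=O
Why: Seyferth–Gilbert homologation in the Ohira–Bestmann variant converts the aldehyde into the terminal alkyne under mild base without touching the remote stereocentre or the alkene.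

Step 5
Reactants: 7 (4R,5E)-4-ethyloct-5-en-1-yne
Product: 9 (1E,4R,5E)-2,4-diethyl-1-iodoocta-1,5-diene, via alkenylcopper 8 (not isolated)
Conditions: EtMgBr (1.2 equiv), CuBr·SMe2 (1.2 equiv), Et2O/Me2S, −45 °C; 7, −25 °C; then iodine, THF, −40 to 0 °C
Reagents that add atoms: ethylmagnesium bromide, CC[Mg]Br; iodine, [I][I]
Why: Normant carbocupration: ethylcopper adds syn across the terminal alkyne with ethyl at the internal carbon, and iodinolysis of the carbon–copper bond with retention fixes the E trisubstituted alkene (ethyl cis to iodine) needed for C7=C8.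

Step 6
Reactants: 9 (1E,4R,5E)-2,4-diethyl-1-iodoocta-1,5-diene
Product: 12 potassium [(1E,4R,5E)-2,4-diethylocta-1,5-dien-1-yl]trifluoroborate, via alkenyllithium 10 (not isolated), via lithium alkenyltriisopropoxyborate 11 (not isolated)
Conditions: t-BuLi (2.1 equiv), Et2O, −78 °C; B(OiPr)3 (1.5 equiv), −78 °C to rt; aq. KHF2, MeOH, rt
Reagents that add atoms: triisopropyl borate, CC(C)OB(OC(C)C)OC(C)C; potassium hydrogen difluoride, [K+].F[H-]F
Why: iodine–lithium exchange and boration both proceed with retention of the alkene geometry, and KHF2 converts the borate into the bench-stable trifluoroborate (standard alkenyl iodide to alkenyltrifluoroborate sequence).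

Step 7
Reactants: 13 methyl propanoate
Product: 14 2-methoxybut-1-ene
Conditions: Cp2TiMe2 (dimethyltitanocene, 2 equiv), toluene/THF, 65 °C, dark; product distilled out
Reagents that add atoms: dimethyltitanocene, C[Ti](C)(C1C=CC=C1)C1C=CC=C1
Why: Petasis methylenation: thermally generated Cp2Ti=CH2 converts the ester carbonyl group into the enol ether by [2+2] addition and cycloreversion, which places the double bond regiospecifically at the terminal position.

Step 8
Reactants: 14 2-methoxybut-1-ene; 15 3-(trimethylsilyl)prop-2-ynal
Product: 17 (3S)-5,5-dimethoxy-1-(trimethylsilyl)hept-1-yn-3-ol, via enol ether 16 (not isolated)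
Conditions: Ti(OiPr)4, N-(3,5-di-tert-butylsalicylidene)-2-amino-2′-hydroxy-1,1′-binaphthyl (the enantiomer that gives 3S) and 3,5-di-tert-butylsalicylic acid (5 mol % each), 14 (8 equiv), Et2O, 0 °C; then MeOH, PPTS (5 mol %), 0 °C
Reagents that add atoms: methanol, CO
Why: catalytic asymmetric carbonyl-ene (acetone-aldol-type) addition of a 2-methoxyalkene to an ynal, in which the chiral titanium Schiff-base complex shields one aldehyde face and sets the 3S carbinol; methanol then adds to the enol ether in the Markovnikov sense to give the dimethyl ketal.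

Step 9
Reactants: 17 (3S)-5,5-dimethoxy-1-(trimethylsilyl)hept-1-yn-3-ol
Product: 20 (aS)-(5,5-dimethoxyhepta-1,2-dien-1-yl)trimethylsilane, via sulfonylhydrazine 18 (not isolated), via propargylic diazene 19 (not isolated)
Conditions: PPh3, DEAD, 2-nitrobenzenesulfonylhydrazide (1.5 equiv each), THF, −15 °C, then 23 °C
Reagents that add atoms: none
Why: Myers allene synthesis: Mitsunobu displacement by the sulfonylhydrazide with inversion, loss of 2-nitrobenzenesulfinic acid and retro-ene loss of N2 with suprafacial hydrogen transfer amount to an anti SN2′ delivery of hydrogen, so the 3S carbinol is converted stereospecifically into the (aS)-allenylsilane.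

Step 10
Reactants: 20 (aS)-(5,5-dimethoxyhepta-1,2-dien-1-yl)trimethylsilane; 21 hydrogen peroxide; 22 trimethyl orthoformate
Product: 25 (4R)-6-ethyl-4-ethynyl-3,6-dimethoxy-1,2-dioxane, via hydroperoxy ketal 23 (not isolated), via peroxy orthoformate 24 (not isolated)
Conditions: 21 (1.2 equiv, anhydrous Et2O solution), PPTS (5 mol %), CH2Cl2, 0 °C; 22 (3 equiv), 0 °C to rt, volatiles removed in vacuo; Me3SiOTf (10 mol %), 2,6-di-tert-butyl-4-methylpyridine (10 mol %), CH2Cl2, −78 to −50 °C; pyridine quench
Reagents that add atoms: none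
Why: Proposed new method: acid-catalysed exchange turns the ketal into hydroperoxy ketal 23 and, with 22, into peroxy orthoformate 24; Me3SiOTf then removes a methoxy group from the orthoformate carbon, and the resulting methoxy(peroxy)carbenium ion at C3 is attacked intramolecularly by the allene terminus C4 (SE2′), the β-silyl vinyl cation losing Me3Si+ to leave the ethynyl group and to regenerate the silyl triflate. The closest known reaction types are the Lewis-acid-mediated additions of allyl- and allenylsilanes to acetals and orthoformates (Hosomi–Sakurai type, anti SE2′) and the C–C bond-forming substitutions of monoperoxy acetals through peroxycarbenium ions. The 1,2-dioxane closes in a 6-exo mode with respect to the allene, with the O2=C3 carbenium unit endocyclic, through a chair-like array O1–O2–C3···C4–C5–C6. The one new stereocentre that counts, C4, is set by axis-to-centre chirality transfer: C3 must bond anti to the carbon–silicon bond of the (aS)-allene, which should give 4R for either configuration of the acetal carbons C3 and C6, both of which are reset later. The step needs ionisation at C3 and not at C6, which the orthoester level of C3 secures (a cation stabilised by two oxygens forms far more readily than the peroxycarbenium ion of a ketal); it needs carbon attack by the allene in preference to reversible oxygen attack, which the β-silicon effect and the six-membered geometry secure; and it needs survival of the O–O bond, which the non-reducing, buffered, low-temperature conditions secure.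

Step 11
Reactants: 25 (4R)-6-ethyl-4-ethynyl-3,6-dimethoxy-1,2-dioxane
Product: 26 (4S)-4,6-diethyl-3,6-dimethoxy-1,2-dioxane
Conditions: KO2C–N=N–CO2K (6 equiv), AcOH (12 equiv), CH2Cl2, 0 °C to rt
Reagents that add atoms: none
Why: diimide reduction: HN=NH, released from the azodicarboxylate, transfers hydrogen concertedly to the alkyne and then to the vinyl group and leaves the O–O bond and the acetals untouched (no other unsaturation is present); C4 changes its descriptor by priority only, not its geometry.

Step 12
Reactants: 26 (4S)-4,6-diethyl-3,6-dimethoxy-1,2-dioxane; 12 potassium [(1E,4R,5E)-2,4-diethylocta-1,5-dien-1-yl]trifluoroborate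
Product: 28 (4S,6R)-6-[(1E,4R,5E)-2,4-diethylocta-1,5-dien-1-yl]-4,6-diethyl-3-methoxy-1,2-dioxane, via alkenyldifluoroborane 27 (not isolated)
Conditions: 12 (1.5 equiv), BF3·OEt2 (3 equiv), CH2Cl2/MeCN, −40 to −20 °C; aq. NaHCO3
Reagents that add atoms: none
Why: Proposed new method: BF3 converts 12 into the alkenyldifluoroborane 27, which removes the methoxy group from the ketal carbon C6 (its tertiary peroxycarbenium ion forms faster than the secondary one at C3) and hands the alkenyl group from the resulting alkenyl(methoxy)difluoroborate to C6 with retention of the alkene geometry; attack along the axial trajectory of the half-chair with the C4 ethyl group pseudo-equatorial should put the alkenyl group axial and trans to that ethyl group (6R); the closest known reaction types are the BF3-mediated coupling of alkenyl- and alkynyltrifluoroborates with acetals through oxocarbenium ions and the Lewis-acid-mediated allylation and enol-silane alkylation of peroxyketals through peroxycarbenium ions.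

Step 13
Reactants: 28 (4S,6R)-6-[(1E,4R,5E)-2,4-diethylocta-1,5-dien-1-yl]-4,6-diethyl-3-methoxy-1,2-dioxane; 29 tert-butyl[(1-methoxyethenyl)oxy]dimethylsilane
Product: 30 methyl 2-[(3S,4S,6R)-6-[(1E,4R,5E)-2,4-diethylocta-1,5-dien-1-yl]-4,6-diethyl-1,2-dioxan-3-yl]acetate
Conditions: 29 (2 equiv), Me3SiOTf (0.3 equiv), CH2Cl2, −78 °C; pyridine, then aq. NaHCO3
Reagents that add atoms: none
Why: Mukaiyama-type substitution of a cyclic monoperoxy acetal by a silyl ketene acetal, a reaction established for 3-alkoxy-1,2-dioxolanes and 3-alkoxy-1,2-dioxanes: Me3SiOTf ionises the C3–OMe bond, and the ketene acetal should attack the endocyclic peroxycarbenium ion along the axial trajectory of the half-chair in which both ring ethyl groups are pseudo-equatorial, that is cis to the C4 ethyl group and on the face opposite to the axial C6 alkenyl group, which sets 3S.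

Step 14
Reactants: 30 methyl 2-[(3S,4S,6R)-6-[(1E,4R,5E)-2,4-diethylocta-1,5-dien-1-yl]-4,6-diethyl-1,2-dioxan-3-yl]acetate
Product: 32 plakortide N, via lithium carboxylate 31 (not isolated)
Conditions: LiOH (3 equiv), THF/H2O, 0 °C; then 1 M HCl to pH 3, 0 °C
Reagents that add atoms: lithium hydroxide, [Li+].[OH-]
Why: saponification of an unhindered methyl ester at 0 °C, conditions that 1,2-dioxane-3-acetic esters tolerate; no stereocentre is touched, and cold, brief treatment should avoid base-induced cleavage of the peroxide.

**Compound list**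

1 | (E)-pent-2-enal | CC/C=C/C=O | starting material
2 | (3R,4E)-hept-4-en-3-ol | CC/C=C/[C@H](O)CC | intermediate
3 | triethyl orthoacetate | CC(OCC)(OCC)OCC | starting material
4 | 1-ethoxy-1-[(3R,4E)-hept-4-en-3-yloxy]ethene (ketene acetal) | CC/C=C/[C@H](OC(=C)OCC)CC | intermediate
5 | ethyl (3R,4E)-3-ethylhept-4-enoate | CC/C=C/[C@H](CC)CC(=O)OCC | intermediate
6 | (3R,4E)-3-ethylhept-4-enal | CC/C=C/[C@H](CC)CC=O | intermediate
7 | (4R,5E)-4-ethyloct-5-en-1-yne | CC/C=C/[C@H](CC)CC#C | intermediate
8 | [(1E,4R,5E)-2,4-diethylocta-1,5-dien-1-yl]copper | CC/C=C/[C@H](CC)C/C(=C/[Cu])CC | intermediate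
9 | (1E,4R,5E)-2,4-diethyl-1-iodoocta-1,5-diene | CC/C=C/[C@H](CC)C/C(=C/I)CC | intermediate
10 | [(1E,4R,5E)-2,4-diethylocta-1,5-dien-1-yl]lithium | CC/C=C/[C@H](CC)C/C(=C/[Li])CC | intermediate
11 | lithium [(1E,4R,5E)-2,4-diethylocta-1,5-dien-1-yl]tri(propan-2-yloxy)borate | CC/C=C/[C@H](CC)C/C(=C/[B-](OC(C)C)(OC(C)C)OC(C)C)CC.[Li+] | intermediate
12 | potassium [(1E,4R,5E)-2,4-diethylocta-1,5-dien-1-yl]trifluoroborate | CC/C=C/[C@H](CC)C/C(=C/[B-](F)(F)F)CC.[K+] | intermediate
13 | methyl propanoate | CCC(=O)OC | starting material
14 | 2-methoxybut-1-ene | CCC(=C)OC | intermediate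
15 | 3-(trimethylsilyl)prop-2-ynal | C[Si](C)(C)C#CC=O | starting material
16 | (3S)-5-methoxy-1-(trimethylsilyl)hept-5-en-1-yn-3-ol (enol ether, both alkene isomers) | CC=C(OC)C[C@H](O)C#C[Si](C)(C)C | intermediate
17 | (3S)-5,5-dimethoxy-1-(trimethylsilyl)hept-1-yn-3-ol | CCC(OC)(OC)C[C@H](O)C#C[Si](C)(C)C | intermediate
18 | N-[(3R)-5,5-dimethoxy-1-(trimethylsilyl)hept-1-yn-3-yl]-2-nitrobenzenesulfonohydrazide | CCC(OC)(OC)C[C@@H](N(N)S(=O)(=O)c1ccccc1[N+](=O)[O-])C#C[Si](C)(C)C | intermediate
19 | [(3R)-5,5-dimethoxy-1-(trimethylsilyl)hept-1-yn-3-yl]diazene | CCC(OC)(OC)C[C@@H](N=N)C#C[Si](C)(C)C | intermediate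
20 | (aS)-(5,5-dimethoxyhepta-1,2-dien-1-yl)trimethylsilane (allene axis S, P helicity) | CCC(OC)(OC)CC([H])=[C@@]=C([H])[Si](C)(C)C | intermediate
21 | hydrogen peroxide | OO | starting material
22 | trimethyl orthoformate | COC(OC)OC | starting material
23 | (aS)-(5-hydroperoxy-5-methoxyhepta-1,2-dien-1-yl)trimethylsilane (both epimers at the ketal carbon) | CCC(OC)(OO)CC([H])=[C@@]=C([H])[Si](C)(C)C | intermediate
24 | (aS)-{5-[(dimethoxymethyl)peroxy]-5-methoxyhepta-1,2-dien-1-yl}trimethylsilane (both epimers at the ketal carbon) | CCC(OC)(OOC(OC)OC)CC([H])=[C@@]=C([H])[Si](C)(C)C | intermediate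
25 | (4R)-6-ethyl-4-ethynyl-3,6-dimethoxy-1,2-dioxane (epimers at C3 and C6) | CCC1(OC)C[C@H](C#C)C(OC)OO1 | intermediate
26 | (4S)-4,6-diethyl-3,6-dimethoxy-1,2-dioxane (epimers at C3 and C6) | CCC1(OC)C[C@H](CC)C(OC)OO1 | intermediate
27 | [(1E,4R,5E)-2,4-diethylocta-1,5-dien-1-yl]difluoroborane | CC/C=C/[C@H](CC)C/C(=C/B(F)F)CC | intermediate
28 | (4S,6R)-6-[(1E,4R,5E)-2,4-diethylocta-1,5-dien-1-yl]-4,6-diethyl-3-methoxy-1,2-dioxane (epimers at C3) | CC/C=C/[C@H](CC)C/C(=C/[C@@]1(CC)C[C@H](CC)C(OC)OO1)CC | intermediate
29 | tert-butyl[(1-methoxyethenyl)oxy]dimethylsilane | C=C(OC)O[Si](C)(C)C(C)(C)C | starting material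
30 | methyl 2-[(3S,4S,6R)-6-[(1E,4R,5E)-2,4-diethylocta-1,5-dien-1-yl]-4,6-diethyl-1,2-dioxan-3-yl]acetate | CC/C=C/[C@H](CC)C/C(=C/[C@@]1(CC)C[C@H](CC)[C@H](CC(=O)OC)OO1)CC | intermediate
31 | lithium 2-[(3S,4S,6R)-6-[(1E,4R,5E)-2,4-diethylocta-1,5-dien-1-yl]-4,6-diethyl-1,2-dioxan-3-yl]acetate | CC/C=C/[C@H](CC)C/C(=C/[C@@]1(CC)C[C@H](CC)[C@H](CC(=O)[O-])OO1)CC.[Li+] | intermediate
32 | plakortide N, 2-[(3S,4S,6R)-6-[(1E,4R,5E)-2,4-diethylocta-1,5-dien-1-yl]-4,6-diethyl-1,2-dioxan-3-yl]acetic acid | CC/C=C/[C@H](CC)C/C(=C/[C@@]1(CC)C[C@H](CC)[C@H](CC(=O)O)OO1)CC | target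

**Step count and risks**

Total step count: 14. Longest linear sequence: 9 steps (steps 1 to 6, then 12 to 14); the ring branch (steps 7 to 11) joins at step 12.

Steps most likely to fail:

1. Step 10 (carries the label). What may go wrong: ionisation at the ketal carbon C6 in place of the orthoformate carbon, transfer of the peroxide away from C6 by acid-catalysed exchange (loss of the tether), or attack of the allene on a second molecule. The fallback sets out from 20 and comes back at 25; it uses known chemistry and makes the C3–C4 bond between two molecules, closing the ring afterwards through oxygen. 20 and HC(OMe)3 with catalytic Me3SiOTf (CH2Cl2, −78 °C) should give, by the established anti SE2′ propargylation of orthoformates and acetals by allenylsilanes, (2R)-2-ethynyl-1,1,4,4-tetramethoxyhexane F1 with the same axis-to-centre transfer. Ethereal H2O2 with catalytic camphorsulfonic acid (CH2Cl2, 0 °C) should then exchange one methoxy group at each acetal carbon (peroxyketalisation of a masked 1,4-dicarbonyl compound) and give 25.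

2. Step 12 (carries the label). What may go wrong: no transfer of the hindered alkenyl group to the tertiary cation (proton loss to an enol peroxide, Criegee-type fragmentation of the peroxycarbenium ion, participation of the C3 methoxy oxygen), or poor facial selectivity at C6. The fallback sets out from 20 and 9 and comes back at 28; it uses known chemistry but gives up the control at C6, because the C6–C7 bond is made by carbonyl addition before the peroxide ring exists. F1 (from 20 as in the first fallback) is reduced with diimide to (2S)-2-ethyl-1,1,4,4-tetramethoxyhexane F2. PPTS in wet acetone should cleave the ketal faster than the acetal and give (5S)-5-ethyl-6,6-dimethoxyhexan-3-one F3. Alkenyllithium 10 (from 9 and t-BuLi), transmetallated with CeCl3, adds to F3 to give (5S)-3-[(1E,4R,5E)-2,4-diethylocta-1,5-dien-1-yl]-5-ethyl-6,6-dimethoxyhexan-3-ol F4 as both carbinol epimers. Ethereal H2O2 with camphorsulfonic acid turns the acetal into a hydroperoxy acetal whose OOH group captures the tertiary allylic cation in a six-membered ring closure (acid-mediated perhydrolysis of a tertiary allylic alcohol). This should give 28 and its C6 epimer, which have to be separated by chromatography.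

3. Step 13. What may go wrong: ionisation of the tertiary allylic C6–O1 bond by the Lewis acid (ring opening, elimination) in competition with ionisation at C3, or attack on the equatorial face at C3 (loss of the 3,4-cis relationship). The fallback sets out from 28 and comes back at 30; it uses known chemistry, attaching the acetate by olefination and re-closing the ring through oxygen. Mild hydrolysis of 28 (AcOH/H2O/THF, rt) gives the cyclic peroxy hemiacetal (4S,6R)-6-[(1E,4R,5E)-2,4-diethylocta-1,5-dien-1-yl]-4,6-diethyl-1,2-dioxan-3-ol F5. Its open hydroperoxy aldehyde form reacts with Ph3P=CHCO2Me (Wittig reaction, CH2Cl2, rt) to give methyl (2E,4S,6R,7E,10R,11E)-4,6,8,10-tetraethyl-6-hydroperoxytetradeca-2,7,11-trienoate F6. Catalytic Et2NH in CF3CH2OH should close the ring by intramolecular conjugate addition of the hydroperoxide (oxa-Michael addition), giving 30 and its C3 epimer for separation.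

**Further compounds**

F1 | step 10 | (2R)-2-ethynyl-1,1,4,4-tetramethoxyhexane | CCC(OC)(OC)C[C@H](C#C)C(OC)OC
F2 | step 12 | (2S)-2-ethyl-1,1,4,4-tetramethoxyhexane | CCC(OC)(OC)C[C@H](CC)C(OC)OC
F3 | step 12 | (5S)-5-ethyl-6,6-dimethoxyhexan-3-one | CCC(=O)C[C@H](CC)C(OC)OC
F4 | step 12 | (5S)-3-[(1E,4R,5E)-2,4-diethylocta-1,5-dien-1-yl]-5-ethyl-6,6-dimethoxyhexan-3-ol (both carbinol epimers) | CC/C=C/[C@H](CC)C/C(=C/C(O)(CC)C[C@H](CC)C(OC)OC)CC
F5 | step 13 | (4S,6R)-6-[(1E,4R,5E)-2,4-diethylocta-1,5-dien-1-yl]-4,6-diethyl-1,2-dioxan-3-ol (epimers at C3) | CC/C=C/[C@H](CC)C/C(=C/[C@@]1(CC)C[C@H](CC)C(O)OO1)CC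
F6 | step 13 | methyl (2E,4S,6R,7E,10R,11E)-4,6,8,10-tetraethyl-6-hydroperoxytetradeca-2,7,11-trienoate | CC/C=C/[C@H](CC)C/C(=C/[C@](CC)(OO)C[C@H](CC)/C=C/C(=O)OC)CC
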